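Ring A is closed last at C4–C5 (halimane numbering) by a ring-contracting Claisen rearrangement. It exploits the γ,δ-unsaturated carbonyl array C19–C4–C5–C10=C1 of ring A: in the precursor, a 2-cyclohexenyl-3,4-dihydro-2H-pyran-5-carboxylate, oxygen ties C1 to the future C4-methyl carbon C19. One [3,3] shift through an enforced boat forms C4–C5, sets the quaternary C4 and the C5–H stereocentres by chirality transfer from C1, and places the Δ1(10) alkene. The resulting C19 aldehyde is then reduced to methyl. Ring B stems from an asymmetric conjugate addition, C14 from the chiral pool.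

Key step: step 13

Remark on the chemistry: atom labels follow halimane numbering (C4 ester-bearing quaternary carbon, C5 ring-fusion CH, C1=C10 ring alkene, C8 and C9 the methyl-bearing ring B carbons, C11–C15 side chain, C16 the methyl on C13, C18 ester carbon, C19 methyl on C4). "SC" stands for the protected side chain (3S)-3-[(4R)-2,2-dimethyl-1,3-dioxolan-4-yl]-3-[(triethylsilyl)oxy]butyl. The ligand enantiomer in step 1 is the one that delivers methyl to the Re face of C-3 of the enone.

Step 1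
Reactants: 1 2-methylcyclohex-2-en-1-one
Product: 3 trimethyl{[(3R)-2,3-dimethylcyclohex-1-en-1-yl]oxy}silane, via dimethylaluminium enolate 2 (not isolated)
Conditions: Me3Al, CuTC (cat.), chiral BINOL-derived phosphoramidite (cat.), Et2O, −30 °C; then TMSOTf, −30 → 0 °C
Reagents that add atoms: trimethylaluminium, C[Al](C)C; trimethylsilyl trifluoromethanesulfonate, C[Si](C)(C)OS(=O)(=O)C(F)(F)F
Why: Copper-catalysed asymmetric conjugate addition, in which the chiral phosphoramidite–copper complex transfers methyl to the Re face of the β-carbon and so sets C8 as (R), and O-silylation of the regiodefined aluminium enolate stores the C9 nucleophile as its tetrasubstituted silyl enol ether.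

Step 2
Reactants: 4 methyl (4R)-2,2-dimethyl-1,3-dioxolane-4-carboxylate
Product: 5 (4R)-N-methoxy-N,2,2-trimethyl-1,3-dioxolane-4-carboxamide
Conditions: MeNH(OMe)·HCl, i-PrMgCl, THF, −20 °C
Reagents that add atoms: N,O-dimethylhydroxylamine hydrochloride, CNOC.Cl
Why: Weinreb amide formation by ester aminolysis with the chloromagnesium amide proceeds at low temperature without touching the α-alkoxy stereocentre (the future C14).

Step 3
Reactants: 5 (4R)-N-methoxy-N,2,2-trimethyl-1,3-dioxolane-4-carboxamide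
Product: 6 1-[(4R)-2,2-dimethyl-1,3-dioxolan-4-yl]prop-2-en-1-one
Conditions: CH2=CHMgBr, THF, −78 → 0 °C; cold aq. citric acid quench; used at once
Reagents that add atoms: vinylmagnesium bromide, C=C[Mg]Br
Why: Weinreb ketone synthesis, in which the chelated tetrahedral adduct survives until the acidic quench, so that a single vinyl group adds and the C14 centre is carried over unchanged.

Step 4
Reactants: 3 trimethyl{[(3R)-2,3-dimethylcyclohex-1-en-1-yl]oxy}silane; 6 1-[(4R)-2,2-dimethyl-1,3-dioxolan-4-yl]prop-2-en-1-one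
Product: 7 (2S,3R)-2-{3-[(4R)-2,2-dimethyl-1,3-dioxolan-4-yl]-3-oxopropyl}-2,3-dimethylcyclohexan-1-one
Conditions: BF3·OEt2, CH2Cl2, −78 °C; aq. NaHCO3
Reagents that add atoms: none
Why: Mukaiyama–Michael addition, in which C9 of the silyl enol ether attacks the BF3-activated vinyl ketone on the face anti to the adjacent C8 methyl (pseudoaxial to avoid A1,2 strain with the C9 methyl), giving the quaternary centre with C11 trans to that methyl while C14 is never enolised.

Step 5
Reactants: 7 (2S,3R)-2-{3-[(4R)-2,2-dimethyl-1,3-dioxolan-4-yl]-3-oxopropyl}-2,3-dimethylcyclohexan-1-one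
Product: 8 (2S,3R)-2-{(3S)-3-[(4R)-2,2-dimethyl-1,3-dioxolan-4-yl]-3-hydroxybutyl}-2,3-dimethylcyclohexan-1-one
Conditions: MeMgBr, Et2O/CH2Cl2, −78 °C; aq. NH4Cl
Reagents that add atoms: methylmagnesium bromide, C[Mg]Br
Why: Chelation-controlled (Cram-chelate) Grignard addition, in which magnesium bridges the C13 ketone oxygen and the dioxolane oxygen on C14 and methyl attacks the face opposite C15 to give the (13S) tertiary alcohol, while the hindered α-quaternary ring ketone should not react at −78 °C.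

Step 6
Reactants: 8 (2S,3R)-2-{(3S)-3-[(4R)-2,2-dimethyl-1,3-dioxolan-4-yl]-3-hydroxybutyl}-2,3-dimethylcyclohexan-1-one
Product: 9 (2S,3R)-2,3-dimethyl-2-SC-cyclohexan-1-one
Conditions: TESOTf, 2,6-lutidine, CH2Cl2, −78 → 0 °C
Reagents that add atoms: triethylsilyl trifluoromethanesulfonate, CC[Si](CC)(CC)OS(=O)(=O)C(F)(F)F
Why: Silylation of the tertiary alcohol with the silyl triflate gives a base- and heat-stable triethylsilyl ether that keeps the hydroxyl out of the organolithium, borane and acid-catalysed steps.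

Step 7
Reactants: 9 (2S,3R)-2,3-dimethyl-2-SC-cyclohexan-1-one
Product: 10 (E)-2,4,6-triisopropylbenzenesulfonylhydrazone of ketone 9
Conditions: 2,4,6-triisopropylbenzenesulfonyl hydrazide, PPTS (cat.), THF, rt
Reagents that add atoms: 2,4,6-triisopropylbenzenesulfonyl hydrazide, CC(C)c1cc(C(C)C)c(c(C(C)C)c1)S(=O)(=O)NN
Why: Hydrazone condensation places the sulfonamide N–H syn to the only enolisable position (C5), as the Shapiro reaction of step 10 requires.

Step 8
Reactants: 11 methyl 5-chloro-5-oxopentanoate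
Product: 12 methyl 5-[methoxy(methyl)amino]-5-oxopentanoate
Conditions: MeNH(OMe)·HCl, pyridine, CH2Cl2, 0 °C → rt
Reagents that add atoms: N,O-dimethylhydroxylamine hydrochloride, CNOC.Cl
Why: Weinreb amide formation by acylation of the amine with the acid chloride is much faster than any reaction at the methyl ester.

Step 9
Reactants: 12 methyl 5-[methoxy(methyl)amino]-5-oxopentanoate
Product: 14 methyl (2E)-3-methoxy-2-{3-[methoxy(methyl)amino]-3-oxopropyl}prop-2-enoate, via sodium formyl-ester enolate 13 (not isolated)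
Conditions: NaH, HCO2Me, THF, 0 °C → rt; then Me2SO4, DMF, rt
Reagents that add atoms: methyl formate, COC=O; dimethyl sulfate, COS(=O)(=O)OC; sodium hydride, [Na+].[H-] (sodium of intermediate 13 only)
Why: Crossed Claisen condensation with methyl formate occurs at the more acidic ester α-carbon (C4), and O-methylation of the formyl-ester enolate with the hard electrophile dimethyl sulfate gives the β-methoxyacrylate that carries C18 and the masked C19 (either alkene isomer serves).

Step 10
Reactants: 10 (E)-2,4,6-triisopropylbenzenesulfonylhydrazone of ketone 9; 14 methyl (2E)-3-methoxy-2-{3-[methoxy(methyl)amino]-3-oxopropyl}prop-2-enoate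
Product: 16 methyl (2E)-3-methoxy-2-{3-oxo-3-[(5R,6S)-5,6-dimethyl-6-SC-cyclohex-1-en-1-yl]propyl}prop-2-enoate, via vinyllithium 15 (not isolated)
Conditions: n-BuLi (2.2 equiv), THF, −78 → 0 °C; then 14, −78 °C; aq. NH4Cl
Reagents that add atoms: n-butyllithium, [Li]CCCC (lithium of intermediate 15 only)
Why: Shapiro reaction (double deprotonation, loss of sulfinate and N2) gives the C10 vinyllithium with the C5=C10 alkene regiospecifically because C9 is quaternary, and its acylation by the Weinreb amide stops at the enone through the chelated tetrahedral intermediate.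

Step 11
Reactants: 16 methyl (2E)-3-methoxy-2-{3-oxo-3-[(5R,6S)-5,6-dimethyl-6-SC-cyclohex-1-en-1-yl]propyl}prop-2-enoate
Product: 17 methyl (2E)-2-{(3R)-3-hydroxy-3-[(5R,6S)-5,6-dimethyl-6-SC-cyclohex-1-en-1-yl]propyl}-3-methoxyprop-2-enoate
Conditions: (S)-Me-CBS oxazaborolidine (cat.), catecholborane, toluene, −78 °C; MeOH quench
Reagents that add atoms: none
Why: Corey–Bakshi–Shibata reduction, in which the α-branched cyclohexenyl group acts as the large substituent so that the (S)-oxazaborolidine delivers hydride to give the (R)-allylic alcohol at C1 under reagent control, leaving ester and enol ether untouched.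

Step 12
Reactants: 17 methyl (2E)-2-{(3R)-3-hydroxy-3-[(5R,6S)-5,6-dimethyl-6-SC-cyclohex-1-en-1-yl]propyl}-3-methoxyprop-2-enoate
Product: 18 methyl (2R)-2-[(5R,6S)-5,6-dimethyl-6-SC-cyclohex-1-en-1-yl]-3,4-dihydro-2H-pyran-5-carboxylate
Conditions: PPTS (cat.), toluene, 4 Å MS, 80 °C
Reagents that add atoms: none
Why: Acid-catalysed intramolecular alkoxy exchange on the β-methoxyacrylate (oxa-Michael addition, then loss of methanol) closes the six-membered enol ether, and since the C1–O bond is not broken the (R) centre is retained.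

Step 13
Reactants: 18 methyl (2R)-2-[(5R,6S)-5,6-dimethyl-6-SC-cyclohex-1-en-1-yl]-3,4-dihydro-2H-pyran-5-carboxylate
Product: 19 methyl (1R,5S,6R,8aR)-1-formyl-5,6-dimethyl-5-SC-1,2,3,5,6,7,8,8a-octahydronaphthalene-1-carboxylate
Conditions: o-dichlorobenzene (degassed), BHT (cat.), base-washed sealed tube, 200 °C
Reagents that add atoms: none
Why: Heating should induce a concerted [3,3]-sigmatropic (Claisen) shift of the cyclic allyl vinyl ether C4=C19–O–C1–C10=C5, in which the O–C1 bond breaks while C4–C5 forms, giving the C19 aldehyde and the C1=C10 alkene. The closest known reaction type is the thermal Claisen rearrangement of 2-alkenyl-3,4-dihydro-2H-pyrans to cyclohex-3-enecarbaldehydes, together with that of allyl β-alkoxyacrylates to α-formyl esters. Ring A closes as a ring contraction of the pyran through a bicyclo[2.2.2]-like boat array with C4 and C1 as bridgeheads, the only geometry the C2–C3 tether allows. C5 is set by suprafacial chirality transfer from the (R)-C1–O centre, which puts C4 on the ring B face anti to the C9 methyl; C4 is set by the boat, which aligns C19 with C10 and so places the formyl carbon cis to C6 and the ester cis to H5. The step needs the [3,3] shift to outrun retro-hetero-Diels–Alder cleavage and elimination of the allylic oxygen. The enol ether geometry fixed by the pyran ring, the position of C6 fixed by ring B and the single reactive rotamer about C1–C10 leave one boat and hence one diastereomer.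

Step 14
Reactants: 19 methyl (1R,5S,6R,8aR)-1-formyl-5,6-dimethyl-5-SC-1,2,3,5,6,7,8,8a-octahydronaphthalene-1-carboxylate
Product: 21 methyl (1R,5S,6R,8aR)-1,5,6-trimethyl-5-SC-1,2,3,5,6,7,8,8a-octahydronaphthalene-1-carboxylate, via tosylhydrazone 20 (not isolated)
Conditions: TsNHNH2, MeOH, rt; evaporate; catecholborane, CHCl3, 0 °C; then NaOAc·3H2O, 60 °C
Reagents that add atoms: p-toluenesulfonohydrazide, Cc1ccc(cc1)S(=O)(=O)NN (retained in intermediate 20 only)
Why: Tosylhydrazone reduction with catecholborane, in which hydride adds to C=N, acetate triggers loss of sulfinate and the diazene expels N2, should turn the C19 formyl group into the methyl group without touching the quaternary C4, the ester or the alkene.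

Step 15
Reactants: 21 methyl (1R,5S,6R,8aR)-1,5,6-trimethyl-5-SC-1,2,3,5,6,7,8,8a-octahydronaphthalene-1-carboxylate
Product: 22 methyl (1R,5S,6R,8aR)-5-[(3S,4R)-3,4,5-trihydroxy-3-methylpentyl]-1,5,6-trimethyl-1,2,3,5,6,7,8,8a-octahydronaphthalene-1-carboxylate
Conditions: 1 M aq. HCl, THF/MeOH, rt
Reagents that add atoms: none
Why: Acetal hydrolysis and protodesilylation in aqueous acid remove the acetonide and the triethylsilyl ether, while the hindered methyl ester and the trisubstituted alkene should stay intact.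

Step 16
Reactants: 22 methyl (1R,5S,6R,8aR)-5-[(3S,4R)-3,4,5-trihydroxy-3-methylpentyl]-1,5,6-trimethyl-1,2,3,5,6,7,8,8a-octahydronaphthalene-1-carboxylate
Product: 23 methyl (1R,5S,6R,8aR)-5-[(3S,4R)-4,5-bis(acetyloxy)-3-hydroxy-3-methylpentyl]-1,5,6-trimethyl-1,2,3,5,6,7,8,8a-octahydronaphthalene-1-carboxylate
Conditions: Ac2O, pyridine, rt
Reagents that add atoms: acetic anhydride, CC(=O)OC(C)=O
Why: Acylation with acetic anhydride in pyridine esterifies the primary C15 and secondary C14 hydroxyls, whereas the tertiary C13 hydroxyl is too hindered to react without forcing conditions.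

Compound list
1 | 2-methylcyclohex-2-en-1-one | CC1=CCCCC1=O | starting material
2 | dimethylaluminium (3R)-2,3-dimethylcyclohex-1-en-1-olate | C[Al](C)OC1=C(C)[C@H](C)CCC1 | intermediate
3 | trimethyl{[(3R)-2,3-dimethylcyclohex-1-en-1-yl]oxy}silane | C[Si](C)(C)OC1=C(C)[C@H](C)CCC1 | intermediate
4 | methyl (4R)-2,2-dimethyl-1,3-dioxolane-4-carboxylate | COC(=O)[C@H]1COC(C)(C)O1 | starting material
5 | (4R)-N-methoxy-N,2,2-trimethyl-1,3-dioxolane-4-carboxamide | CON(C)C(=O)[C@H]1COC(C)(C)O1 | intermediate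
6 | 1-[(4R)-2,2-dimethyl-1,3-dioxolan-4-yl]prop-2-en-1-one | C=CC(=O)[C@H]1COC(C)(C)O1 | intermediate
7 | (2S,3R)-2-{3-[(4R)-2,2-dimethyl-1,3-dioxolan-4-yl]-3-oxopropyl}-2,3-dimethylcyclohexan-1-one | O=C1CCC[C@@H](C)[C@]1(C)CCC(=O)[C@H]2COC(C)(C)O2 | intermediate
8 | (2S,3R)-2-{(3S)-3-[(4R)-2,2-dimethyl-1,3-dioxolan-4-yl]-3-hydroxybutyl}-2,3-dimethylcyclohexan-1-one | O=C1CCC[C@@H](C)[C@]1(C)CC[C@](C)(O)[C@H]2COC(C)(C)O2 | intermediate
9 | (2S,3R)-2,3-dimethyl-2-SC-cyclohexan-1-one (triethylsilyl ether of 8) | O=C1CCC[C@@H](C)[C@]1(C)CC[C@](C)(O[Si](CC)(CC)CC)[C@H]2COC(C)(C)O2 | intermediate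
10 | (E)-2,4,6-triisopropylbenzenesulfonylhydrazone of ketone 9 | CC(C)c1cc(C(C)C)c(c(C(C)C)c1)S(=O)(=O)N/N=C2\CCC[C@@H](C)[C@]2(C)CC[C@](C)(O[Si](CC)(CC)CC)[C@H]3COC(C)(C)O3 | intermediate
11 | methyl 5-chloro-5-oxopentanoate | COC(=O)CCCC(Cl)=O | starting material
12 | methyl 5-[methoxy(methyl)amino]-5-oxopentanoate | COC(=O)CCCC(=O)N(C)OC | intermediate
13 | sodium enolate of methyl 2-formyl-5-[methoxy(methyl)amino]-5-oxopentanoate | [Na+].[O-]C=C(CCC(=O)N(C)OC)C(=O)OC | intermediate
14 | methyl (2E)-3-methoxy-2-{3-[methoxy(methyl)amino]-3-oxopropyl}prop-2-enoate | CO/C=C(\CCC(=O)N(C)OC)C(=O)OC | intermediate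
15 | (5R,6S)-5,6-dimethyl-6-SC-cyclohex-1-en-1-yllithium | [Li]C1=CCC[C@@H](C)[C@]1(C)CC[C@](C)(O[Si](CC)(CC)CC)[C@H]2COC(C)(C)O2 | intermediate
16 | methyl (2E)-3-methoxy-2-{3-oxo-3-[(5R,6S)-5,6-dimethyl-6-SC-cyclohex-1-en-1-yl]propyl}prop-2-enoate | CO/C=C(\CCC(=O)C1=CCC[C@@H](C)[C@]1(C)CC[C@](C)(O[Si](CC)(CC)CC)[C@H]2COC(C)(C)O2)C(=O)OC | intermediate
17 | methyl (2E)-2-{(3R)-3-hydroxy-3-[(5R,6S)-5,6-dimethyl-6-SC-cyclohex-1-en-1-yl]propyl}-3-methoxyprop-2-enoate | CO/C=C(\CC[C@@H](O)C1=CCC[C@@H](C)[C@]1(C)CC[C@](C)(O[Si](CC)(CC)CC)[C@H]2COC(C)(C)O2)C(=O)OC | intermediate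
18 | methyl (2R)-2-[(5R,6S)-5,6-dimethyl-6-SC-cyclohex-1-en-1-yl]-3,4-dihydro-2H-pyran-5-carboxylate | COC(=O)C1=CO[C@H](CC1)C2=CCC[C@@H](C)[C@]2(C)CC[C@](C)(O[Si](CC)(CC)CC)[C@H]3COC(C)(C)O3 | intermediate
19 | methyl (1R,5S,6R,8aR)-1-formyl-5,6-dimethyl-5-SC-1,2,3,5,6,7,8,8a-octahydronaphthalene-1-carboxylate | COC(=O)[C@]1(C=O)CCC=C2[C@H]1CC[C@@H](C)[C@]2(C)CC[C@](C)(O[Si](CC)(CC)CC)[C@H]3COC(C)(C)O3 | intermediate
20 | (E)-N-tosylhydrazone of aldehyde 19 | COC(=O)[C@]1(/C=N/NS(=O)(=O)c4ccc(C)cc4)CCC=C2[C@H]1CC[C@@H](C)[C@]2(C)CC[C@](C)(O[Si](CC)(CC)CC)[C@H]3COC(C)(C)O3 | intermediate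
21 | methyl (1R,5S,6R,8aR)-1,5,6-trimethyl-5-SC-1,2,3,5,6,7,8,8a-octahydronaphthalene-1-carboxylate | COC(=O)[C@]1(C)CCC=C2[C@H]1CC[C@@H](C)[C@]2(C)CC[C@](C)(O[Si](CC)(CC)CC)[C@H]3COC(C)(C)O3 | intermediate
22 | methyl (1R,5S,6R,8aR)-5-[(3S,4R)-3,4,5-trihydroxy-3-methylpentyl]-1,5,6-trimethyl-1,2,3,5,6,7,8,8a-octahydronaphthalene-1-carboxylate | COC(=O)[C@]1(C)CCC=C2[C@H]1CC[C@@H](C)[C@]2(C)CC[C@](C)(O)[C@@H](CO)O | intermediate
23 | methyl (1R,5S,6R,8aR)-5-[(3S,4R)-4,5-bis(acetyloxy)-3-hydroxy-3-methylpentyl]-1,5,6-trimethyl-1,2,3,5,6,7,8,8a-octahydronaphthalene-1-carboxylate (CNP0238486.1) | COC(=O)[C@]1(C)CCC=C2[C@H]1CC[C@@H](C)[C@]2(C)CC[C@](C)(O)[C@@H](COC(C)=O)OC(C)=O | target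

Total step count: 16. Longest linear sequence: 13 steps (steps 2, 3, 4, 5, 6, 7, 10, 11, 12, 13, 14, 15, 16).

Steps most likely to fail

Step 13 (key step). The [3,3] shift of this hindered, ester-deactivated enol ether may be slower than thermal cleavage of the pyran ring (retro-hetero-Diels–Alder) or loss of the allylic C1–O bond. The fallback closes ring A by an intermolecular Diels–Alder reaction and sets out from ketone 9. Addition of vinylmagnesium bromide (CeCl3, THF, −78 °C) should give the tertiary allylic alcohol (2S,3R)-1-ethenyl-2,3-dimethyl-2-SC-cyclohexan-1-ol F1. Dehydration with the Burgess reagent, for which only C5 offers a β-hydrogen, should give the diene (5R,6S)-1-ethenyl-5,6-dimethyl-6-SC-cyclohex-1-ene F2. Cycloaddition of F2 with methyl methacrylate (toluene, 110 °C, or Et2AlCl, −20 °C) forms C2–C3 and C4–C5 together. The ortho, ester-exo adduct formed anti to the C9 methyl is 21, where the route is rejoined after separation from regio- and stereoisomers; this fallback gives up the stereospecificity of the main route.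

Step 10. Formation of the hindered vinyllithium may be incomplete, or it may be consumed by proton transfer from the α-CH2 of 14 or by attack at the acrylate instead of the amide. The fallback sets out from ketone 9, which is converted (KHMDS, PhNTf2, THF, −78 °C) into the enol triflate (5R,6S)-5,6-dimethyl-6-SC-cyclohex-1-en-1-yl trifluoromethanesulfonate F3. Amide 14 is reduced (DIBAL-H, −78 °C) to the aldehyde methyl (2E)-3-methoxy-2-(3-oxopropyl)prop-2-enoate F4. Nozaki–Hiyama–Kishi coupling of F3 with F4 (CrCl2, cat. NiCl2, DMF) should give the allylic alcohol methyl (2E)-2-{3-hydroxy-3-[(5R,6S)-5,6-dimethyl-6-SC-cyclohex-1-en-1-yl]propyl}-3-methoxyprop-2-enoate F5 as a mixture of C1 epimers. Dess–Martin oxidation returns to enone 16.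

Step 14. Base-induced retro-Claisen loss of the formyl group from the α-formyl ester may compete during decomposition of the hydrazone adduct, and hydride addition at the neopentyl C=N may be sluggish. The fallback sets out from aldehyde 19. NaBH4 (MeOH, 0 °C) should give the neopentyl alcohol methyl (1R,5S,6R,8aR)-1-(hydroxymethyl)-5,6-dimethyl-5-SC-1,2,3,5,6,7,8,8a-octahydronaphthalene-1-carboxylate F6. PhOC(S)Cl, pyridine and DMAP convert it into the O-phenyl thionocarbonate of that alcohol F7. Barton–McCombie deoxygenation (Bu3SnH, AIBN, toluene, 110 °C) returns to 21.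

Further compounds
F1 | step 13 | (2S,3R)-1-ethenyl-2,3-dimethyl-2-SC-cyclohexan-1-ol (either C1 epimer) | C=CC1(O)CCC[C@@H](C)[C@]1(C)CC[C@](C)(O[Si](CC)(CC)CC)[C@H]2COC(C)(C)O2
F2 | step 13 | (5R,6S)-1-ethenyl-5,6-dimethyl-6-SC-cyclohex-1-ene | C=CC1=CCC[C@@H](C)[C@]1(C)CC[C@](C)(O[Si](CC)(CC)CC)[C@H]2COC(C)(C)O2
F3 | step 10 | (5R,6S)-5,6-dimethyl-6-SC-cyclohex-1-en-1-yl trifluoromethanesulfonate | FC(F)(F)S(=O)(=O)OC1=CCC[C@@H](C)[C@]1(C)CC[C@](C)(O[Si](CC)(CC)CC)[C@H]2COC(C)(C)O2
F4 | step 10 | methyl (2E)-3-methoxy-2-(3-oxopropyl)prop-2-enoate | CO/C=C(\CCC=O)C(=O)OC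
F5 | step 10 | methyl (2E)-2-{3-hydroxy-3-[(5R,6S)-5,6-dimethyl-6-SC-cyclohex-1-en-1-yl]propyl}-3-methoxyprop-2-enoate (both C1 epimers) | CO/C=C(\CCC(O)C1=CCC[C@@H](C)[C@]1(C)CC[C@](C)(O[Si](CC)(CC)CC)[C@H]2COC(C)(C)O2)C(=O)OC
F6 | step 14 | methyl (1R,5S,6R,8aR)-1-(hydroxymethyl)-5,6-dimethyl-5-SC-1,2,3,5,6,7,8,8a-octahydronaphthalene-1-carboxylate | COC(=O)[C@]1(CO)CCC=C2[C@H]1CC[C@@H](C)[C@]2(C)CC[C@](C)(O[Si](CC)(CC)CC)[C@H]3COC(C)(C)O3
F7 | step 14 | O-phenyl thionocarbonate of alcohol F6 | COC(=O)[C@]1(COC(=S)Oc4ccccc4)CCC=C2[C@H]1CC[C@@H](C)[C@]2(C)CC[C@](C)(O[Si](CC)(CC)CC)[C@H]3COC(C)(C)O3
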